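The numbers in the tables were computed for an exercise.

The leftover in birch shows how far that flask goes: acidic substrate stands at 61% of its charge at 8.00 min, and 62.5% is what remains if each free base takes one acidic substrate. Free base is then the limiting reagent in birch, and on that count the share of the charge that is taken is

r = min(1, [free base]/[acidic substrate])

| setting | alder | cedar | birch | elm | grey | blue | ochre | amber | teal |
|---|---|---|---|---|---|---|---|---|---|
| acidic substrate | 0.012 M | 0.049 M | 0.14 M | 0.050 M | 0.050 M | 0.015 M | 0.030 M | 0.15 M | 0.050 M |
| free base | 0.0525 M | 0.0525 M | 0.0525 M | 0.0525 M | 0.0525 M | 0.0525 M | 0.0525 M | 0.0525 M | 0.0525 M |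
| electrophile | 0.055 M | 0.055 M | 0.055 M | 0.046 M | 0.0300 M | 0.0550 M | 0.0200 M | 0.0300 M | 0.0550 M |
| temperature | 20 °C | 32 °C | 20 °C | 32 °C | 40 °C | 25 °C | 25 °C | 25 °C | 25 °C |
| remark | run made earlier | run made earlier | run made earlier | run made earlier |  |  |  |  |  |
| time |  |  |  |  | 30 min | 30 min | 30 min | 30 min | 30 min |

| run | time / min | target / % | acidic substrate / % |
|---|---|---|---|
| alder | 4.00 | 56 | 0 |
| alder | 8.00 | 49 | 3 |
| alder | 12.0 | 45 | 0 |
| alder | 15.0 | 40 | 0 |
| alder | 20.0 | 38 | 0 |
| cedar | 4.00 | 29 | 9 |
| cedar | 8.00 | 31 | 3 |
| cedar | 12.0 | 31 | 3 |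
| cedar | 15.0 | 32 | 1 |
| cedar | 20.0 | 33 | 1 |
| birch | 4.00 | 17 | 62 |
| birch | 8.00 | 16 | 61 |
| birch | 12.0 | 15 | 64 |
| birch | 15.0 | 15 | 64 |
| birch | 20.0 | 14 | 60 |
| elm | 2.00 | 25 | 18 |
| elm | 5.00 | 28 | 5 |
| elm | 10.0 | 28 | 1 |
| elm | 15.0 | 31 | 2 |
| elm | 20.0 | 28 | 0 |

(standard deviation of a reading: 1.5 percentage points)



- ranking by amount of target, in percent of the acidic substrate charged, from high to low, at 30 min (grey / blue / ochre / amber / teal)
- the amount of target, in percent of the acidic substrate charged of the flask you put first, at 30 min
- the amount of target, in percent of the acidic substrate charged of the flask you put last, at 30 min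

The first minutes are the uptake: alder shows 0% acidic substrate at 4.00 min, elm 5% at 5.00 min, and target appears in the same minutes.

The middle is read from alder and birch, both at 20 °C with 0.055 M electrophile. Birch has a factor 4.38 more substrate taken, yet divided by r their readings at 20.0 min agree:

birch: 14% / 37.5% = 37.3%
alder: r = 1, so 38%

Their mean is 37.7%; this is Y, the target per substrate taken, a reading with the scatter of these two flasks, taken at 20.0 min and 20 °C.

At the end of its readings target changes less in alder. Alder loses 7 percentage points between its first two readings and 2 points between its last two, although that gap is longer, and cedar reads between 31% and 33% from 12.0 min on. This reckoning therefore holds Y until the asked time.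

Blue, with r = 1 and 0.015 M acidic substrate against alder's 0.012 M, gets about 37.7% in this reckoning. Teal, also with r = 1, has 0.050 M acidic substrate against cedar's 0.049 M and stands at 25 °C against cedar's 32 °C, so this reckoning puts it between cedar's 33% and Y, below blue. Amber is scaled by r and by electrophile, since elm's 28% against cedar's 33% falls roughly in step with its electrophile, 0.046 M against 0.055 M:

amber: 7.19%

The forecast differs on first place: teal > blue > ochre > grey > amber, with top 36% and low 8%. Of blue it says “starts near 58%, then decays to about 25%”.

The flasks give blue > teal > ochre > grey > amber, with top 39.1% and low 8.54%.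

    acidic substrate + free base ⇌ protonated base + anion, settled at all times (K = 2.66, ΔH = −75.0 kJ/mol)
    electrophile + anion → target (k = 22.3 /M/min, Ea = 42.0 kJ/mol)
    anion → side product (k = 0.0624 /min, Ea = 96.0 kJ/mol)
    target ⇌ isomer of the product (K = 0.920, k = 0.258 /min, Ea = 93.0 kJ/mol, ΔH = −9.00 kJ/mol)
    anion → decomposed reagent (k = 0.301 /min, Ea = 90.0 kJ/mol)
    (constants at 25 °C)

In blue the relaxation half-life of target and isomer of the product, both ways together, is 1.29 min, short against the 30 min of the run. Blue holds 39.1% target beside 36.0% isomer of the product at 30.0 min, and 39.1% target at 300 min. With r = 1, blue's Y is 39.1%, against the 37.7% reckoned. The neighbour of blue charged with 0.013 M free base has r = 86.7% and keeps 13% of its acidic substrate; Y gives 32.7% for it, and the flask holds 34.0% target.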